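**Plan**

1. Retrosynthesis first removes the C8 acetate, the C8 hydrogen and the C2/C3 hydrogens (ester, then a 3-methoxy-2-ene-4,8-dione), then the C5 O-methyl group and the C8 carbonyl (as its dimethyl ketal).
2. The central cut is C5–C6. With the target numbered C1 (allyl bridgehead), C2 (CH2), C3 (CH–OMe), C4 (C=O), C5 (OMe bridgehead), C6 (CH–Ar), C7 (CH–CH3), C8 (CH–OAc), the oxygen on C5 beside the C4 carbonyl in ring C1–C7–C6–C5–C8 is the trace of an α-ketol in which C6 has moved from C4 to C5. Undoing that shift gives a bicyclo[2.2.2]oct-2-en-5-one with a hydroxyl on bridgehead C4.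
3. Cutting C4–C6 and C1–C7 of that bicycle (retro-Diels–Alder) leaves (E)-methylisoeugenol and a 6,6-dimethoxycyclohexa-2,4-dienone made from apiole.
4. Forward order: arene → dienone → [4+2] (bicyclo[2.2.2]octene) → 1,2-shift closing the five-membered ring (bicyclo[3.2.1]octene) → methyl ether → C8 ketone → double reduction → acetate.
5. Stereochemistry: trans C6/C7 from the E alkene, aryl orientation from the endo transition state, C1 and C5 from the cage, absolute configuration by resolution of the bridgehead ketol, C8 by thermodynamically controlled ketyl reduction, C3 by kinetic exo protonation of an enolate.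

Key step: step 6

Assumption: apiole and (E)-methylisoeugenol are bought; the atom labels C1–C8 of the target are kept for every bicyclic compound (in the bicyclo[2.2.2] series C4 is the oxygen-bearing bridgehead and C5–C8 the keto/ketal bridge), Ar = 3,4-dimethoxyphenyl, and exo means on the side of C8.

**Route**

Step 1
Reactants: 1 apiole
Product: 3 5-allyl-3,6-dimethoxybenzene-1,2-diol, via chloromethyl ether dichloroborinate 2 (not isolated)
Conditions: BCl3 (1.2 equiv), CH2Cl2, −78 → 0 °C; then H2O
Reagents that add atoms: none
Why: Lewis-acid ether cleavage, in which BCl3 opens the acetal-type O–CH2–O unit far faster than it demethylates aryl methyl ethers and leaves the unactivated alkene alone at low temperature; 2 is hydrolysed on work-up.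

Step 2
Reactants: 3 5-allyl-3,6-dimethoxybenzene-1,2-diol
Product: 4 3-allyl-2,5-dimethoxy-6-(triisopropylsilyloxy)phenol
Conditions: TIPSCl (1.05 equiv), imidazole, DMF, 0 °C
Reagents that add atoms: triisopropylsilyl chloride (CC(C)[Si](Cl)(C(C)C)C(C)C)
Why: Sterically governed mono-silylation, in which the hydroxyl beside the methoxy group that has a ring C–H on its other side (and can lie in the ring plane) is less crowded than the hydroxyl beside the methoxy group twisted out of plane by the allyl group; the bulky silyl chloride sharpens the difference, and base-mediated O-to-O silyl migration lets the mixture settle on the less congested ether.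

Step 3
Reactants: 4 3-allyl-2,5-dimethoxy-6-(triisopropylsilyloxy)phenol; 5 (E)-methylisoeugenol
Product: 7 rac-1-allyl-6-(3,4-dimethoxyphenyl)-3,8,8-trimethoxy-7-methyl-4-(triisopropylsilyloxy)bicyclo[2.2.2]oct-2-en-5-one (aryl syn to C2=C3; methyl syn to the C5–C8 bridge), via masked ortho-benzoquinone 6 (not isolated)
Conditions: PhI(OAc)2, MeOH, 0 °C; evaporate; 5 (5 equiv), toluene, 110 °C
Reagents that add atoms: methanol (CO)
Why: Oxidative dearomatisation of a 2-methoxyphenol with PhI(OAc)2 in methanol gives dienone 6 (the bulky silyl group keeps methanol away from the other ortho carbon), and its inverse-electron-demand Diels–Alder reaction with 5 joins the nucleophilic β-carbon of the styrene to the allyl-bearing diene terminus and the benzylic carbon to the silyloxy terminus, with the aryl group under the diene (endo) and the E geometry carried into a trans C6/C7 pair; 6 is achiral, so 7 should form as the racemate.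

Step 4
Reactants: 7 rac-silyl ether adduct
Product: 8 rac-1-allyl-6-(3,4-dimethoxyphenyl)-4-hydroxy-3,8,8-trimethoxy-7-methylbicyclo[2.2.2]oct-2-en-5-one
Conditions: TBAF, AcOH, THF, 0 → 25 °C
Reagents that add atoms: none
Why: Fluoride-induced silyl ether cleavage, buffered with acetic acid so that the bridgehead alkoxide is protonated before it can rearrange; ketal and enol ether are inert to these conditions.

Step 5
Reactants: 8 rac-bridgehead ketol
Product: 9 bridgehead ketol, single enantiomer (configuration as in the SMILES)
Conditions: preparative HPLC, amylose tris(3,5-dimethylphenylcarbamate) on silica, hexane/i-PrOH, 25 °C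
Reagents that add atoms: none
Why: Resolution by chromatography on a chiral stationary phase, to which the hydroxy ketone offers hydrogen-bonding sites; the absolute configuration of the two fractions is to be assigned by X-ray diffraction or by comparing calculated with recorded ECD curves.

Step 6
Reactants: 9 bridgehead ketol, single enantiomer
Product: 10 1-allyl-6-endo-(3,4-dimethoxyphenyl)-5-hydroxy-3,8,8-trimethoxy-7-exo-methylbicyclo[3.2.1]oct-2-en-4-one
Conditions: t-BuOK (0.2 equiv), THF, 0 → 25 °C
Reagents that add atoms: none
Why: Deprotonation of the C4 hydroxyl gives an alkoxide whose C4–C6 bond moves with its electron pair to the adjacent C5 carbonyl carbon while C4 becomes the ketone and C5 the new tertiary alkoxide, an α-ketol (acyloin) rearrangement of the kind known for bridgehead ketols of bicyclo[2.2.2]octenones. The five-membered ring C1–C7–C6–C5–C8 closes through this suprafacial 1,2-shift, which contracts the former six-membered ring C1–C7–C6–C4–C5–C8 by one atom (a ring contraction, not an exo or endo cyclisation), and the six-membered ring C1–C2–C3–C4–C5–C8 is carried over unchanged. The only new stereocentre, C5, is dictated by the cage, since C6 can reach C5 only on the face it already spans; the migrating carbon keeps its configuration, so the trans aryl/methyl pair and the aryl orientation toward the former C2=C3 bridge (endo in 10) are preserved. The step needs C6 and not the vinylic C3 to migrate and the equilibrium to lie forward; the C4–C6 and C4–C3 bonds are equally aligned with the C5 carbonyl, so the choice is thermodynamic, and only C6 migration gives the conjugated C2=C3–C4=O methoxy enone in the less strained bicyclo[3.2.1]octene, which reversible catalytic-base conditions should allow the system to reach.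

Step 7
Reactants: 10 tertiary ketol
Product: 11 1-allyl-6-endo-(3,4-dimethoxyphenyl)-3,5,8,8-tetramethoxy-7-exo-methylbicyclo[3.2.1]oct-2-en-4-one
Conditions: NaH, MeI, DMF, 0 °C
Reagents that add atoms: iodomethane (CI)
Why: Williamson etherification of a tertiary alkoxide that has no enolisable neighbour (C3 is sp2, C5 quaternary) and whose only other channel, the reverse ketol shift, is uphill.

Step 8
Reactants: 11 methyl ether ketal
Product: 12 1-allyl-6-endo-(3,4-dimethoxyphenyl)-3,5-dimethoxy-7-exo-methylbicyclo[3.2.1]oct-2-ene-4,8-dione
Conditions: TFA/H2O (9:1), CH2Cl2, 0 → 25 °C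
Reagents that add atoms: water (O)
Why: Acid-catalysed ketal hydrolysis, placed here because 11 has no epimerisable centre and its methoxy enone (a diosphenol ether, whose protonation would put charge next to the carbonyl) is far less acid-labile than a simple enol ether.

Step 9
Reactants: 12 ene-4,8-dione
Product: 14 1-allyl-6-endo-(3,4-dimethoxyphenyl)-8-hydroxy-3-endo,5-dimethoxy-7-exo-methylbicyclo[3.2.1]octan-4-one (hydroxyl syn to the C2–C4 bridge), via dilithium enolate alkoxide 13 (not isolated)
Conditions: Li (5 equiv), NH3(l)/THF, t-BuOH (2 equiv), −78 °C; isoprene; NH4Cl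
Reagents that add atoms: none
Why: Dissolving-metal (Birch-type) reduction, in which the enone takes two electrons and a proton at C2 to give the C3=C4 lithium enolate that shields C4, while the strained C8 ketone is reduced through its ketyl under thermodynamic control (as in camphor-to-borneol reductions) so that the oxygen ends on the C2–C4 side, away from the exo C7 methyl that a kinetic hydride would avoid; on quenching, the enolate should be protonated at C3 from the open exo (C8) face, the endo face lying under the C6 aryl, which leaves the C3 methoxy endo.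

Step 10
Reactants: 14 hydroxy ketone
Product: 15 target, (1S,3S,5S,6S,7R,8S)-8-acetoxy-1-allyl-6-(3,4-dimethoxyphenyl)-3,5-dimethoxy-7-methylbicyclo[3.2.1]octan-4-one (skeleton numbering)
Conditions: Ac2O, pyridine, DMAP (cat.), 25 °C
Reagents that add atoms: acetic anhydride (CC(=O)OC(C)=O)
Why: DMAP-catalysed acylation of the hindered secondary alcohol under mildly basic conditions that should neither open the β-hydroxy ketone by retro-aldol cleavage nor epimerise C3.

**Compound list**

1 | apiole (5-allyl-4,7-dimethoxy-1,3-benzodioxole) | C=CCc1cc(OC)c2OCOc2c1OC | starting material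
2 | chloromethyl ether dichloroborinate of the opened dioxole (either oxygen may carry boron) | C=CCc1cc(OC)c(OCCl)c(OB(Cl)Cl)c1OC | intermediate (not isolated)
3 | 5-allyl-3,6-dimethoxybenzene-1,2-diol | C=CCc1cc(OC)c(O)c(O)c1OC | intermediate
4 | 3-allyl-2,5-dimethoxy-6-(triisopropylsilyloxy)phenol | C=CCc1cc(OC)c(O[Si](C(C)C)(C(C)C)C(C)C)c(O)c1OC | intermediate
5 | (E)-methylisoeugenol | C/C=C/c1ccc(OC)c(OC)c1 | starting material
6 | 5-allyl-3,6,6-trimethoxy-2-(triisopropylsilyloxy)cyclohexa-2,4-dien-1-one | C=CCC1=CC(OC)=C(O[Si](C(C)C)(C(C)C)C(C)C)C(=O)C1(OC)OC | intermediate (not isolated)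
7 | rac-1-allyl-6-Ar-3,8,8-trimethoxy-7-methyl-4-(triisopropylsilyloxy)bicyclo[2.2.2]oct-2-en-5-one, Ar syn to C2=C3, CH3 syn to C5–C8 (racemate, one enantiomer drawn) | C=CC[C@]12C=C(OC)[C@@](O[Si](C(C)C)(C(C)C)C(C)C)(C(=O)C2(OC)OC)[C@H](c3ccc(OC)c(OC)c3)[C@H]1C | intermediate
8 | rac-1-allyl-6-Ar-4-hydroxy-3,8,8-trimethoxy-7-methylbicyclo[2.2.2]oct-2-en-5-one (racemate, one enantiomer drawn) | C=CC[C@]12C=C(OC)[C@@](O)(C(=O)C2(OC)OC)[C@H](c3ccc(OC)c(OC)c3)[C@H]1C | intermediate
9 | the same bridgehead ketol as a single enantiomer | C=CC[C@]12C=C(OC)[C@@](O)(C(=O)C2(OC)OC)[C@H](c3ccc(OC)c(OC)c3)[C@H]1C | intermediate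
10 | 1-allyl-6-endo-Ar-5-hydroxy-3,8,8-trimethoxy-7-exo-methylbicyclo[3.2.1]oct-2-en-4-one | C=CC[C@]12C=C(OC)C(=O)[C@](O)([C@H](c3ccc(OC)c(OC)c3)[C@H]1C)C2(OC)OC | intermediate
11 | 1-allyl-6-endo-Ar-3,5,8,8-tetramethoxy-7-exo-methylbicyclo[3.2.1]oct-2-en-4-one | C=CC[C@]12C=C(OC)C(=O)[C@](OC)([C@H](c3ccc(OC)c(OC)c3)[C@H]1C)C2(OC)OC | intermediate
12 | 1-allyl-6-endo-Ar-3,5-dimethoxy-7-exo-methylbicyclo[3.2.1]oct-2-ene-4,8-dione | C=CC[C@]12C=C(OC)C(=O)[C@](OC)([C@H](c3ccc(OC)c(OC)c3)[C@H]1C)C2=O | intermediate
13 | dilithium C3=C4 enolate C8 alkoxide of 14 | C=CC[C@]12CC(OC)=C([O-])[C@](OC)([C@H](c3ccc(OC)c(OC)c3)[C@H]1C)[C@H]2[O-].[Li+].[Li+] | intermediate (not isolated)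
14 | 1-allyl-6-endo-Ar-8-hydroxy-3-endo,5-dimethoxy-7-exo-methylbicyclo[3.2.1]octan-4-one, OH syn to the C2–C4 bridge | C=CC[C@]12C[C@H](OC)C(=O)[C@](OC)([C@H](c3ccc(OC)c(OC)c3)[C@H]1C)[C@H]2O | intermediate
15 | CNP0344493.1, the 8-acetate of 14 | C=CC[C@]12C[C@H](OC)C(=O)[C@](OC)([C@H](c3ccc(OC)c(OC)c3)[C@H]1C)[C@H]2OC(C)=O | target

**Step count**

Total: 10 steps. Longest linear sequence: 10 steps (1 → 15); 5 is a purchased partner that enters in step 3.

**Steps most likely to fail**

Step 3. The cycloaddition joins a fully substituted, donor-bearing diene to a 1,2-disubstituted alkene and may be slow enough for thermal decay of the dienone, or oxidative loss of the silyl group during dearomatisation, to take over; the endo preference may also be weak. The fallback sets out from 4 and comes back at 7. The oxidation is run as before, dienone 6 is isolated by quick filtration, and the union with 5 is carried out under hole catalysis (tris(4-bromophenyl)aminium hexachloroantimonate (cat.), CH2Cl2, 0 °C). The radical cation of 5 should attack through its β-carbon at the allyl-bearing terminus of the silyloxy diene and close onto the silyloxy terminus, giving the same connectivity by a stepwise cation-radical [4+2] that does not depend on the thermal frontier-orbital match. No compound outside the list is made (F0).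

Step 9. The dissolving-metal step may over-reduce the veratryl ring, expel a methoxy group next to a carbonyl, cleave the non-enolisable 1,3-diketone through amide addition (retro-Claisen), or protonate C3 with poor facial control. The fallback sets out from 12 and comes back at 14, using hydride-transfer chemistry in two operations. Meerwein–Ponndorf–Verley reduction under equilibrating conditions (Al(OiPr)3, i-PrOH with a little acetone, toluene, 80 °C) should reduce the strained C8 ketone in preference to the hindered conjugated C4 carbonyl and settle on the more stable carbinol, 1-allyl-6-endo-Ar-8-hydroxy-3,5-dimethoxy-7-exo-methylbicyclo[3.2.1]oct-2-en-4-one with the hydroxyl syn to the C2–C4 bridge F1. Conjugate reduction of F1 with Stryker's reagent [(Ph3P)CuH]6 in wet benzene, with exo protonation of the copper enolate, then gives 14.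

Step 2. Discrimination between the two phenolic oxygens may be poor, and silyl migration between them may blur it further. The fallback sets out from 3 and comes back at 4, moving the selective event from silylation to desilylation. Exhaustive silylation (TIPSOTf, 2,6-lutidine, CH2Cl2) gives 1-allyl-2,5-dimethoxy-3,4-bis(triisopropylsilyloxy)benzene F2. Brief treatment with K2CO3 in MeOH at 0 °C should then remove the more congested silyl group, the one whose aryloxide (para to the ring C–H and flanked by the twisted methoxy group) is the better leaving group, to give 4.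

**Further compounds**

F0 | step 3 | none | none
F1 | step 9 | 1-allyl-6-endo-(3,4-dimethoxyphenyl)-8-hydroxy-3,5-dimethoxy-7-exo-methylbicyclo[3.2.1]oct-2-en-4-one, OH syn to the C2–C4 bridge | C=CC[C@]12C=C(OC)C(=O)[C@](OC)([C@H](c3ccc(OC)c(OC)c3)[C@H]1C)[C@H]2O
F2 | step 2 | 1-allyl-2,5-dimethoxy-3,4-bis(triisopropylsilyloxy)benzene | C=CCc1cc(OC)c(O[Si](C(C)C)(C(C)C)C(C)C)c(O[Si](C(C)C)(C(C)C)C(C)C)c1OC
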